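The 14-membered carbocycle (ring atoms C1–C14, C1 bearing the isopropenyl group) is opened at C12–C13. The syn C12-methyl/C13-oxygen pair next to C11H2 and the C10 ketone is the hydrated form of a homopropargylic alcohol. A BF3-triggered anti SE2′ attack of a chiral C10-stannylated allene (C10=C11=C12) on the tethered C13 aldehyde should therefore close the ring, create C12 and C13, and leave a C10≡C11 alkyne that the new hydroxyl later converts into the ketone. The precursor is an acyclic C13 aldehyde carrying C1, C4, C5 (acetate), C8 and an (aS)-tributylstannyl allene. It is assembled by lithiation–borylation at C4–C5 from a citronellal-derived benzoate and a secondary boronic ester.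

Key step: step 20

Assumption: both enantiomers of sparteine, 3-[(tert-butyldiphenylsilyl)oxy]propan-1-ol and isopropenylboronic acid pinacol ester are bought; the labels C1–C14 in names and comments are the ring numbers defined above (TBS = tert-butyldimethylsilyl, TBDPS = tert-butyldiphenylsilyl, pin = pinacolato).

Step 1
Reactants: 1 (S)-citronellal
Product: 2 (S)-4,8-dimethylnon-7-en-1-yne
Conditions: MeC(O)C(N2)P(O)(OMe)2, K2CO3, MeOH, rt
Reagents that add atoms: dimethyl (1-diazo-2-oxopropyl)phosphonate, CC(=O)C(=[N+]=[N-])P(=O)(OC)OC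
Why: Seyferth–Gilbert homologation in the Ohira–Bestmann variant turns the aldehyde carbon into C10 and adds C11 under mild carbonate conditions, and the β-stereocentre C8 cannot epimerise.

Step 2
Reactants: 2 (S)-4,8-dimethylnon-7-en-1-yne; 3 N-methoxy-N-methylacetamide
Product: 5 (S)-6,10-dimethylundec-9-en-3-yn-2-one, via lithium acetylide 4 (not isolated)
Conditions: n-BuLi, THF, −78 °C; then 3, −78 to 0 °C
Reagents that add atoms: none
Why: Acylation of a lithium acetylide with a Weinreb amide stops at the ynone because the chelated tetrahedral adduct collapses only on work-up, which brings in C12 and its methyl group in one operation.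

Step 3
Reactants: 5 (S)-6,10-dimethylundec-9-en-3-yn-2-one
Product: 6 (2R,6S)-6,10-dimethylundec-9-en-3-yn-2-ol
Conditions: Ru[(R,R)-TsDPEN](p-cymene) (1 mol %), i-PrOH, rt
Reagents that add atoms: none
Why: Noyori asymmetric transfer hydrogenation of an alkynyl methyl ketone, in which the (R,R)-TsDPEN ligand directs hydride to the carbonyl face that gives the (12R)-carbinol while alkyne and alkene stay untouched.

Step 4
Reactants: 6 (2R,6S)-6,10-dimethylundec-9-en-3-yn-2-ol
Product: 7 tert-butyl{[(2R,6S)-6,10-dimethylundec-9-en-3-yn-2-yl]oxy}dimethylsilane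
Conditions: TBSCl, imidazole, CH2Cl2, rt
Reagents that add atoms: tert-butyldimethylsilyl chloride, CC(C)(C)[Si](C)(C)Cl
Why: Standard silyl ether formation masks the C12 hydroxyl against the ozonolysis work-up, the Mitsunobu step and organolithium base.

Step 5
Reactants: 7 tert-butyl{[(2R,6S)-6,10-dimethylundec-9-en-3-yn-2-yl]oxy}dimethylsilane
Product: 9 (4S,8R)-8-(TBSO)-4-methylnon-6-yn-1-ol, via C5 aldehyde 8 (not isolated)
Conditions: O3, CH2Cl2/MeOH, −78 °C; then NaBH4, −78 °C to rt
Reagents that add atoms: ozone, [O-][O+]=O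
Why: Ozonolysis with reductive borohydride work-up cleaves the electron-rich trisubstituted alkene much faster than the internal alkyne and delivers the C5 primary alcohol directly.

Step 6
Reactants: 9 (4S,8R)-8-(TBSO)-4-methylnon-6-yn-1-ol; 10 2,4,6-triisopropylbenzoic acid
Product: 11 (4S,8R)-8-(TBSO)-4-methylnon-6-yn-1-yl 2,4,6-triisopropylbenzoate (fragment A)
Conditions: PPh3, DIAD, THF, 0 °C to rt
Reagents that add atoms: none
Why: Mitsunobu esterification gives the hindered benzoate, which resists nucleophilic attack, directs α-lithiation at C5 and later serves as the leaving group.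

Step 7
Reactants: 12 3-[(tert-butyldiphenylsilyl)oxy]propan-1-ol; 10 2,4,6-triisopropylbenzoic acid
Product: 13 3-(TBDPSO)propyl 2,4,6-triisopropylbenzoate
Conditions: PPh3, DIAD, THF, 0 °C to rt
Reagents that add atoms: none
Why: Mitsunobu esterification converts the three-carbon C13–C14–C1 unit into a carbenoid precursor whose silyl ether already masks the future aldehyde.

Step 8
Reactants: 13 3-(TBDPSO)propyl 2,4,6-triisopropylbenzoate; 14 isopropenylboronic acid pinacol ester
Product: 17 tert-butyl{[(3S)-4-methyl-3-(Bpin)pent-4-en-1-yl]oxy}diphenylsilane, via lithiated benzoate 15 (not isolated), via boronate complex 16 (not isolated)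
Conditions: s-BuLi, (+)-sparteine, Et2O, −78 °C, 5 h; 14, −78 °C, 1 h; then reflux
Reagents that add atoms: none
Why: Sparteine-mediated asymmetric lithiation–borylation, in which s-BuLi/(+)-sparteine removes the pro-R hydrogen to give the (R)-organolithium, borylation proceeds with retention and the isopropenyl group migrates with inversion at carbon, so C1 is set as the (S)-allylic boronic ester.

Step 9
Reactants: 17 tert-butyl{[(3S)-4-methyl-3-(Bpin)pent-4-en-1-yl]oxy}diphenylsilane
Product: 19 tert-butyl{[(3S)-4-methyl-3-[(Bpin)methyl]pent-4-en-1-yl]oxy}diphenylsilane, via chloromethyl boronate complex 18 (not isolated)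
Conditions: BrCH2Cl, n-BuLi, Et2O, −78 °C to rt
Reagents that add atoms: bromochloromethane, ClCBr
Why: Matteson homologation with chloromethyllithium made in situ inserts C2 by a stereoretentive 1,2-migration of the allylic carbon, so C1 is preserved and no allylic transposition occurs.

Step 10
Reactants: 19 tert-butyl{[(3S)-4-methyl-3-[(Bpin)methyl]pent-4-en-1-yl]oxy}diphenylsilane
Product: 21 tert-butyl{[(3S)-4-methyl-3-[2-(Bpin)ethyl]pent-4-en-1-yl]oxy}diphenylsilane, via chloromethyl boronate complex 20 (not isolated)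
Conditions: BrCH2Cl, n-BuLi, Et2O, −78 °C to rt
Reagents that add atoms: bromochloromethane, ClCBr
Why: A second Matteson homologation inserts C3, and over-insertion is avoided because the carbenoid decomposes before the complex rearranges on warming.

Step 11
Reactants: 10 2,4,6-triisopropylbenzoic acid; 22 iodoethane
Product: 23 ethyl 2,4,6-triisopropylbenzoate
Conditions: K2CO3, DMF, 50 °C
Reagents that add atoms: none
Why: SN2 O-alkylation of the hindered carboxylate gives the two-carbon carbenoid precursor that supplies C4 and its methyl group.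

Step 12
Reactants: 23 ethyl 2,4,6-triisopropylbenzoate; 21 tert-butyl{[(3S)-4-methyl-3-[2-(Bpin)ethyl]pent-4-en-1-yl]oxy}diphenylsilane
Product: 26 tert-butyl{[(3S)-4-methyl-3-[(3R)-3-(Bpin)butyl]pent-4-en-1-yl]oxy}diphenylsilane (fragment B), via lithiated benzoate 24 (not isolated), via boronate complex 25 (not isolated)
Conditions: 23, s-BuLi, (−)-sparteine, Et2O, −78 °C, 4 h; 21, −78 °C, 1 h; then reflux
Reagents that add atoms: none
Why: Asymmetric lithiation–borylation, in which s-BuLi/(−)-sparteine gives the (S)-1-lithioethyl benzoate, and retentive borylation followed by invertive 1,2-migration of the primary alkyl group sets C4 as the (R)-secondary boronic ester.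

Step 13
Reactants: 11 fragment A benzoate; 26 fragment B boronic ester
Product: 30 (3S,6R,7S,10S,14R)-14-(TBSO)-1-(TBDPSO)-6,10-dimethyl-3-(prop-1-en-2-yl)pentadec-12-yn-7-ol, via lithiated benzoate 27 (not isolated), via boronate complex 28 (not isolated), via C5 boronic ester 29 (not isolated)
Conditions: 11, s-BuLi, (+)-sparteine, Et2O, −78 °C, 5 h; 26, −78 °C, 1 h; reflux; then H2O2, NaOH, THF, 0 °C to rt
Reagents that add atoms: hydrogen peroxide, OO
Why: Asymmetric lithiation–borylation–oxidation, in which the (R)-lithiated benzoate from s-BuLi/(+)-sparteine captures 26 with retention, C4 migrates with retention at C4 and inversion at C5, and stereoretentive peroxide oxidation gives the anti (4R,5S) alcohol under reagent control.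

Step 14
Reactants: 30 C5 alcohol
Product: 31 (3S,6R,7S,10S,14R)-14-(TBSO)-1-(TBDPSO)-6,10-dimethyl-3-(prop-1-en-2-yl)pentadec-12-yn-7-yl acetate
Conditions: Ac2O, DMAP (cat.), pyridine, rt
Reagents that add atoms: acetic anhydride, CC(=O)OC(C)=O
Why: DMAP-catalysed acetylation of the only free hydroxyl installs the final C5 acetate, which also serves as protecting group for the rest of the route.

Step 15
Reactants: 31 C5 acetate
Product: 32 (3S,6R,7S,10S,14R)-1-(TBDPSO)-14-hydroxy-6,10-dimethyl-3-(prop-1-en-2-yl)pentadec-12-yn-7-yl acetate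
Conditions: CSA (cat.), MeOH/CH2Cl2, 0 °C
Reagents that add atoms: none
Why: Acid-catalysed methanolysis cleaves the unhindered secondary TBS ether while the far more acid-stable primary TBDPS ether and the acetate survive.

Step 16
Reactants: 32 propargylic alcohol
Product: 33 (3S,6R,7S,10S,14R)-1-(TBDPSO)-14-(mesyloxy)-6,10-dimethyl-3-(prop-1-en-2-yl)pentadec-12-yn-7-yl acetate
Conditions: MsCl, Et3N, CH2Cl2, −78 °C
Reagents that add atoms: methanesulfonyl chloride, CS(=O)(=O)Cl
Why: Low-temperature sulfonylation activates the C12 oxygen without touching the C12–O bond, so the (R) configuration is kept and the crude mesylate is used at once.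

Step 17
Reactants: 33 propargylic mesylate; 34 tributyltin hydride
Product: 35 (3S,6R,7S,10S,aS)-1-(TBDPSO)-6,10-dimethyl-3-(prop-1-en-2-yl)-12-(tributylstannyl)pentadeca-12,13-dien-7-yl acetate
Conditions: 34, LiN(i-Pr)2, THF, 0 °C; CuBr·SMe2, −78 °C; then 33, −78 °C
Reagents that add atoms: none
Why: Anti SN2′ displacement of a propargylic mesylate by a stannylcopper reagent, in which tin enters at C10 opposite the departing mesylate so that the (12R) centre becomes the (aS) allene axis, and the soft copper reagent spares the acetate at −78 °C.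

Step 18
Reactants: 35 allenylstannane silyl ether
Product: 36 (3S,6R,7S,10S,aS)-1-hydroxy-6,10-dimethyl-3-(prop-1-en-2-yl)-12-(tributylstannyl)pentadeca-12,13-dien-7-yl acetate
Conditions: TBAF, AcOH (1:1), THF, rt
Reagents that add atoms: none
Why: Fluoride-mediated desilylation buffered with acetic acid frees the C13 alcohol under nearly neutral conditions that neither cleave the acetate nor protonate the allenylstannane.

Step 19
Reactants: 36 allenylstannane alcohol
Product: 37 (3S,6R,7S,10S,aS)-6,10-dimethyl-1-oxo-3-(prop-1-en-2-yl)-12-(tributylstannyl)pentadeca-12,13-dien-7-yl acetate (seco aldehyde)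
Conditions: Dess–Martin periodinane, NaHCO3, CH2Cl2, 0 °C
Reagents that add atoms: none
Why: Bicarbonate-buffered Dess–Martin oxidation releases the aldehyde only after tin is in place, since stannyl anions would add to it, and the buffer keeps acid away from the stannane.

Step 20
Reactants: 37 seco aldehyde
Product: 38 (1S,4R,5S,8S,12R,13R)-13-hydroxy-4,8,12-trimethyl-1-(prop-1-en-2-yl)cyclotetradec-10-yn-5-yl acetate (ring numbering)
Conditions: BF3·OEt2 (3 equiv), CH2Cl2 (1 mM, slow addition of 37), −78 °C; aq. NaHCO3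
Reagents that add atoms: none
Why: Proposed new method: BF3 activates the C13 aldehyde, and the C11=C12 π bond, raised in energy by the C10–Sn bond aligned with it, attacks through C12 on the face opposite tin (anti SE2′), so that C12–C13 forms, C10≡C11 develops and Bu3SnF is lost. The closest known reaction types are the syn-selective intermolecular BF3-promoted additions of chiral allenylstannanes to aldehydes and the Lewis-acid SE′ macrocyclisations of allylic stannane aldehydes to 14-membered carbocycles, whereas the allenyl variant on a flexible, saturated fourteen-atom tether is untested. The single ring, the 14-membered carbocycle, closes 14-exo-trig at the carbonyl carbon with all three allene carbons ending inside the ring, and the linear C9–C10≡C11–C12 unit is free of strain at this ring size. C12 (R) is fixed by the (aS) axis through the anti pathway, which is intrinsic to the stannane, and C13 (R, syn to the methyl) by the open antiperiplanar transition state in which the aldehyde chain C14 avoids the C12 methyl. The step needs chemoselectivity for the stannane over isopropenyl and acetate (secured by the much higher nucleophilicity of the stannane at −78 °C, by the disfavoured 5-endo geometry of the ene alternative and by excess BF3 that saturates the ester), ring closure over oligomerisation (secured by high dilution and slow addition), and aldehyde-face selectivity. Because an α-unbranched aldehyde has only a weak acyclic syn bias, this last point rests on the tether and is the real risk of the route.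

Step 21
Reactants: 38 cycloalkyne alcohol
Product: 40 (1S,4R,5S,8S,12R,13R)-13-hydroxy-4,8,12-trimethyl-10-oxo-1-(prop-1-en-2-yl)cyclotetradecan-5-yl acetate (ring numbering), via bridged dihydrofuran 39 (not isolated)
Conditions: Ph3PAuNTf2 (5 mol %), THF/H2O 10:1, rt
Reagents that add atoms: water, O
Why: Gold-catalysed cycloisomerisation–hydrolysis of a homopropargylic alcohol, in which the C13 hydroxyl adds 5-endo-dig to the activated alkyne at C10 and water opens the resulting enol ether, so oxygen ends on C10 and not C11 and no stereocentre is touched.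

Step 22
Reactants: 40 hydroxy ketone
Product: 41 target CNP0328624.1
Conditions: Ac2O, DMAP (cat.), pyridine, rt
Reagents that add atoms: acetic anhydride, CC(=O)OC(C)=O
Why: DMAP-catalysed acetylation irreversibly traps the open hydroxy-ketone tautomer at the secondary C13 hydroxyl, and C12 (β to the ketone) and C13 cannot epimerise or eliminate under these conditions.

Compound list
1 | (S)-citronellal | CC(C)=CCC[C@H](C)CC=O | starting material
2 | (S)-4,8-dimethylnon-7-en-1-yne | CC(C)=CCC[C@H](C)CC#C | intermediate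
3 | N-methoxy-N-methylacetamide | CC(=O)N(C)OC | starting material
4 | lithium acetylide of 2 | CC(C)=CCC[C@H](C)CC#C[Li] | intermediate
5 | (S)-6,10-dimethylundec-9-en-3-yn-2-one | CC(C)=CCC[C@H](C)CC#CC(C)=O | intermediate
6 | (2R,6S)-6,10-dimethylundec-9-en-3-yn-2-ol | CC(C)=CCC[C@H](C)CC#C[C@@H](C)O | intermediate
7 | TBS ether of 6 | CC(C)=CCC[C@H](C)CC#C[C@@H](C)O[Si](C)(C)C(C)(C)C | intermediate
8 | (4S,8R)-8-(TBSO)-4-methylnon-6-ynal | O=CCC[C@H](C)CC#C[C@@H](C)O[Si](C)(C)C(C)(C)C | intermediate
9 | (4S,8R)-8-(TBSO)-4-methylnon-6-yn-1-ol | OCCC[C@H](C)CC#C[C@@H](C)O[Si](C)(C)C(C)(C)C | intermediate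
10 | 2,4,6-triisopropylbenzoic acid | CC(C)c1cc(C(C)C)c(C(=O)O)c(C(C)C)c1 | starting material
11 | fragment A, 2,4,6-triisopropylbenzoate of 9 | O=C(OCCC[C@H](C)CC#C[C@@H](C)O[Si](C)(C)C(C)(C)C)c1c(C(C)C)cc(C(C)C)cc1C(C)C | intermediate
12 | 3-[(tert-butyldiphenylsilyl)oxy]propan-1-ol | OCCCO[Si](c1ccccc1)(c1ccccc1)C(C)(C)C | starting material
13 | 3-(TBDPSO)propyl 2,4,6-triisopropylbenzoate | O=C(OCCCO[Si](c1ccccc1)(c1ccccc1)C(C)(C)C)c1c(C(C)C)cc(C(C)C)cc1C(C)C | intermediate
14 | isopropenylboronic acid pinacol ester | C=C(C)B1OC(C)(C)C(C)(C)O1 | starting material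
15 | (R)-1-lithio derivative of 13 | O=C(O[C@H]([Li])CCO[Si](c1ccccc1)(c1ccccc1)C(C)(C)C)c1c(C(C)C)cc(C(C)C)cc1C(C)C | intermediate
16 | lithium boronate complex of 15 and 14 | [Li+].O=C(O[C@H]([B-]1(C(C)=C)OC(C)(C)C(C)(C)O1)CCO[Si](c1ccccc1)(c1ccccc1)C(C)(C)C)c1c(C(C)C)cc(C(C)C)cc1C(C)C | intermediate
17 | (S)-allylic boronic ester (boron on C1) | C=C(C)[C@H](CCO[Si](c1ccccc1)(c1ccccc1)C(C)(C)C)B1OC(C)(C)C(C)(C)O1 | intermediate
18 | lithium chloromethyl boronate complex of 17 | [Li+].C=C(C)[C@H](CCO[Si](c1ccccc1)(c1ccccc1)C(C)(C)C)[B-]1(CCl)OC(C)(C)C(C)(C)O1 | intermediate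
19 | (S)-boronic ester (boron on C2) | C=C(C)[C@H](CCO[Si](c1ccccc1)(c1ccccc1)C(C)(C)C)CB1OC(C)(C)C(C)(C)O1 | intermediate
20 | lithium chloromethyl boronate complex of 19 | [Li+].C=C(C)[C@H](CCO[Si](c1ccccc1)(c1ccccc1)C(C)(C)C)C[B-]1(CCl)OC(C)(C)C(C)(C)O1 | intermediate
21 | (S)-boronic ester (boron on C3) | C=C(C)[C@H](CCO[Si](c1ccccc1)(c1ccccc1)C(C)(C)C)CCB1OC(C)(C)C(C)(C)O1 | intermediate
22 | iodoethane | CCI | starting material
23 | ethyl 2,4,6-triisopropylbenzoate | CCOC(=O)c1c(C(C)C)cc(C(C)C)cc1C(C)C | intermediate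
24 | (S)-1-lithioethyl 2,4,6-triisopropylbenzoate | C[C@H]([Li])OC(=O)c1c(C(C)C)cc(C(C)C)cc1C(C)C | intermediate
25 | lithium boronate complex of 24 and 21 | [Li+].C=C(C)[C@H](CCO[Si](c1ccccc1)(c1ccccc1)C(C)(C)C)CC[B-]1(OC(C)(C)C(C)(C)O1)[C@@H](C)OC(=O)c1c(C(C)C)cc(C(C)C)cc1C(C)C | intermediate
26 | fragment B, (1S,4R)-secondary boronic ester (boron on C4) | C=C(C)[C@H](CCO[Si](c1ccccc1)(c1ccccc1)C(C)(C)C)CC[C@@H](C)B1OC(C)(C)C(C)(C)O1 | intermediate
27 | (R)-1-lithio derivative of 11 (lithium on C5) | O=C(O[C@H]([Li])CC[C@H](C)CC#C[C@@H](C)O[Si](C)(C)C(C)(C)C)c1c(C(C)C)cc(C(C)C)cc1C(C)C | intermediate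
28 | lithium boronate complex of 27 and 26 | [Li+].C=C(C)[C@H](CCO[Si](c1ccccc1)(c1ccccc1)C(C)(C)C)CC[C@@H](C)[B-]1(OC(C)(C)C(C)(C)O1)[C@@H](OC(=O)c1c(C(C)C)cc(C(C)C)cc1C(C)C)CC[C@H](C)CC#C[C@@H](C)O[Si](C)(C)C(C)(C)C | intermediate
29 | C5 boronic ester | C=C(C)[C@H](CCO[Si](c1ccccc1)(c1ccccc1)C(C)(C)C)CC[C@@H](C)[C@@H](B1OC(C)(C)C(C)(C)O1)CC[C@H](C)CC#C[C@@H](C)O[Si](C)(C)C(C)(C)C | intermediate
30 | C5 alcohol (C12 OTBS, C13 OTBDPS) | C=C(C)[C@H](CCO[Si](c1ccccc1)(c1ccccc1)C(C)(C)C)CC[C@@H](C)[C@@H](O)CC[C@H](C)CC#C[C@@H](C)O[Si](C)(C)C(C)(C)C | intermediate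
31 | C5 acetate (C12 OTBS, C13 OTBDPS) | C=C(C)[C@H](CCO[Si](c1ccccc1)(c1ccccc1)C(C)(C)C)CC[C@@H](C)[C@@H](OC(C)=O)CC[C@H](C)CC#C[C@@H](C)O[Si](C)(C)C(C)(C)C | intermediate
32 | (12R)-propargylic alcohol | C=C(C)[C@H](CCO[Si](c1ccccc1)(c1ccccc1)C(C)(C)C)CC[C@@H](C)[C@@H](OC(C)=O)CC[C@H](C)CC#C[C@@H](C)O | intermediate
33 | (12R)-propargylic mesylate | C=C(C)[C@H](CCO[Si](c1ccccc1)(c1ccccc1)C(C)(C)C)CC[C@@H](C)[C@@H](OC(C)=O)CC[C@H](C)CC#C[C@@H](C)OS(C)(=O)=O | intermediate
34 | tributyltin hydride | CCCC[SnH](CCCC)CCCC | starting material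
35 | (aS)-allenylstannane, C13 OTBDPS | CCCC[Sn](CCCC)(CCCC)C(C[C@@H](C)CC[C@H](OC(C)=O)[C@H](C)CC[C@H](C(C)=C)CCO[Si](c1ccccc1)(c1ccccc1)C(C)(C)C)=[C@@]=C([H])C | intermediate
36 | (aS)-allenylstannane, C13 alcohol | CCCC[Sn](CCCC)(CCCC)C(C[C@@H](C)CC[C@H](OC(C)=O)[C@H](C)CC[C@H](C(C)=C)CCO)=[C@@]=C([H])C | intermediate
37 | seco aldehyde with (aS)-C10-stannyl allene | CCCC[Sn](CCCC)(CCCC)C(C[C@@H](C)CC[C@H](OC(C)=O)[C@H](C)CC[C@H](C(C)=C)CC=O)=[C@@]=C([H])C | intermediate
38 | 14-membered cycloalkyne with free C13 hydroxyl | C=C(C)[C@H]1CC[C@@H](C)[C@@H](OC(C)=O)CC[C@H](C)CC#C[C@@H](C)[C@H](O)C1 | intermediate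
39 | bridged 2,3-dihydrofuran (O links C13 and C10) | C=C(C)[C@H]1CC[C@@H](C)[C@@H](OC(C)=O)CC[C@H](C)CC2=C[C@@H](C)[C@H](O2)C1 | intermediate
40 | C13-hydroxy C10-ketone | C=C(C)[C@H]1CC[C@@H](C)[C@@H](OC(C)=O)CC[C@H](C)CC(=O)C[C@@H](C)[C@H](O)C1 | intermediate
41 | CNP0328624.1 (1S,4R,5S,8S,12R,13R) | C=C(C)[C@H]1CC[C@@H](C)[C@@H](OC(C)=O)CC[C@H](C)CC(=O)C[C@@H](C)[C@H](OC(C)=O)C1 | target

Total step count: 22. Longest linear sequence: 16 (steps 1–6, then 13–22). Fragment B takes steps 7–10 and 12, and step 11 is a one-step side branch.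

Steps most likely to fail

1) Step 20 (key step).
- What may go wrong: the slow closure of a flexible fourteen-atom chain may be overtaken by oligomerisation or protodestannylation, and the α-unbranched aldehyde may be attacked on the wrong face.
- Fallback approach: stereocontrol is separated from ring closure with known chemistry, namely an intermolecular allenylstannane addition followed by ring-closing alkyne metathesis at C10≡C11. It sets out from 2 (using 10 and 26) and comes back at 38.
- Alkyne 2 is methylated (n-BuLi, MeI) to (S)-5,9-dimethyldec-8-en-2-yne F1. Ozonolysis with NaBH4 work-up gives (S)-4-methyloct-6-yn-1-ol F2, and Mitsunobu esterification with 10 gives the triisopropylbenzoate of F2 F3.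
- Lithiation with s-BuLi/(+)-sparteine, borylation with 26 and oxidation as in step 13 give the methyl-capped C5 alcohol F4. Acetylation gives the methyl-capped C5 acetate F5, TBAF/AcOH gives the methyl-capped C13 alcohol F6, and Dess–Martin oxidation gives the methyl-capped C13 aldehyde F7.
- Purchased (R)-pent-3-yn-2-ol is converted with MsCl/Et3N into (R)-pent-3-yn-2-yl methanesulfonate F8, and then with Bu3SnLi/CuBr·SMe2 into (aS)-tributyl(penta-2,3-dien-2-yl)stannane F9.
- BF3·OEt2 at −78 °C joins F9 and F7 to the syn seco-diyne alcohol F10, and any anti isomer is removed here by chromatography.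
- TESOTf/2,6-lutidine gives the seco-diyne triethylsilyl ether F11. [MesC≡Mo(OSiPh3)3] with 5 Å molecular sieves in toluene closes the cycloalkyne triethylsilyl ether F12 with loss of but-2-yne. PPTS in MeOH then releases 38.

2) Step 13.
- What may go wrong: during the long lithiation of 11, deprotonation at the propargylic positions or attack of the C5 carbanion on the alkyne may compete, and the hindered secondary boronate complex may rearrange sluggishly.
- Fallback approach: C4–C5 is built by crotylboration and the remaining carbons are added to a boronic ester, so the alkyne fragment never meets s-BuLi. It sets out from 7 and 13 and comes back at 30.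
- Ozonolysis of 7 with PPh3 work-up isolates aldehyde 8. Brown crotylboration with (E)-crotyldiisopinocampheylborane made from (+)-Ipc2BOMe gives (3R,4S,7S,11R)-11-(TBSO)-3,7-dimethyldodec-1-en-9-yn-4-ol F13, which carries C4 R and C5 S (anti).
- TESCl/imidazole gives the triethylsilyl ether of F13 F14, and [Ir(cod)Cl]2/dppe with HBpin gives the C2 primary boronic ester F15.
- Benzoate 13 is lithiated with s-BuLi/(−)-sparteine to the (S)-1-lithio derivative of 13 F16. This captures F15 and rearranges to the C1 secondary boronic ester F17.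
- Zweifel olefination (isopropenyllithium, then I2, then NaOMe) replaces boron by isopropenyl with retention and gives the C5 triethylsilyl ether of 30 F18. PPTS in MeOH at 0 °C removes only the triethylsilyl group and gives 30.

3) Step 21.
- What may go wrong: regiocontrol may erode through direct attack of water at C11, the reaction may stop at the bridged enol ether or its ketal, or the cationic gold may engage the isopropenyl group.
- Fallback approach: π-acid hydration is replaced by a tethered hydrosilylation–oxidation. It sets out from 38 and comes back at 40.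
- (Me2HSi)2NH converts 38 into the C13 dimethylsilyl ether F19. [Cp*Ru(MeCN)3]PF6 catalyses intramolecular endo-dig trans-hydrosilylation to the six-membered oxasilacycle F20 with silicon on C10.
- Tamao–Fleming oxidation (H2O2, KF, KHCO3, THF/MeOH) then converts the C10–Si bond into the ketone and frees the C13 hydroxyl, giving 40.

Further compounds
F1 | step 20 | (S)-5,9-dimethyldec-8-en-2-yne | CC(C)=CCC[C@H](C)CC#CC
F2 | step 20 | (S)-4-methyloct-6-yn-1-ol | OCCC[C@H](C)CC#CC
F3 | step 20 | triisopropylbenzoate of F2 | O=C(OCCC[C@H](C)CC#CC)c1c(C(C)C)cc(C(C)C)cc1C(C)C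
F4 | step 20 | methyl-capped C5 alcohol | C=C(C)[C@H](CCO[Si](c1ccccc1)(c1ccccc1)C(C)(C)C)CC[C@@H](C)[C@@H](O)CC[C@H](C)CC#CC
F5 | step 20 | methyl-capped C5 acetate | C=C(C)[C@H](CCO[Si](c1ccccc1)(c1ccccc1)C(C)(C)C)CC[C@@H](C)[C@@H](OC(C)=O)CC[C@H](C)CC#CC
F6 | step 20 | methyl-capped C13 alcohol | C=C(C)[C@H](CCO)CC[C@@H](C)[C@@H](OC(C)=O)CC[C@H](C)CC#CC
F7 | step 20 | methyl-capped C13 aldehyde | C=C(C)[C@H](CC=O)CC[C@@H](C)[C@@H](OC(C)=O)CC[C@H](C)CC#CC
F8 | step 20 | (R)-pent-3-yn-2-yl methanesulfonate | CC#C[C@@H](C)OS(C)(=O)=O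
F9 | step 20 | (aS)-tributyl(penta-2,3-dien-2-yl)stannane | CCCC[Sn](CCCC)(CCCC)C(C)=[C@@]=C([H])C
F10 | step 20 | syn seco-diyne alcohol | C=C(C)[C@H](C[C@@H](O)[C@H](C)C#CC)CC[C@@H](C)[C@@H](OC(C)=O)CC[C@H](C)CC#CC
F11 | step 20 | seco-diyne triethylsilyl ether | C=C(C)[C@H](C[C@@H](O[Si](CC)(CC)CC)[C@H](C)C#CC)CC[C@@H](C)[C@@H](OC(C)=O)CC[C@H](C)CC#CC
F12 | step 20 | cycloalkyne triethylsilyl ether | C=C(C)[C@H]1CC[C@@H](C)[C@@H](OC(C)=O)CC[C@H](C)CC#C[C@@H](C)[C@H](O[Si](CC)(CC)CC)C1
F13 | step 13 | (3R,4S,7S,11R)-11-(TBSO)-3,7-dimethyldodec-1-en-9-yn-4-ol | C=C[C@@H](C)[C@@H](O)CC[C@H](C)CC#C[C@@H](C)O[Si](C)(C)C(C)(C)C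
F14 | step 13 | triethylsilyl ether of F13 | C=C[C@@H](C)[C@@H](O[Si](CC)(CC)CC)CC[C@H](C)CC#C[C@@H](C)O[Si](C)(C)C(C)(C)C
F15 | step 13 | C2 primary boronic ester | CC1(C)OB(CC[C@@H](C)[C@@H](O[Si](CC)(CC)CC)CC[C@H](C)CC#C[C@@H](C)O[Si](C)(C)C(C)(C)C)OC1(C)C
F16 | step 13 | (S)-1-lithio derivative of 13 | O=C(O[C@@H]([Li])CCO[Si](c1ccccc1)(c1ccccc1)C(C)(C)C)c1c(C(C)C)cc(C(C)C)cc1C(C)C
F17 | step 13 | C1 secondary boronic ester | CC1(C)OB(OC1(C)C)[C@H](CCO[Si](c1ccccc1)(c1ccccc1)C(C)(C)C)CC[C@@H](C)[C@@H](O[Si](CC)(CC)CC)CC[C@H](C)CC#C[C@@H](C)O[Si](C)(C)C(C)(C)C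
F18 | step 13 | C5 triethylsilyl ether of 30 | C=C(C)[C@H](CCO[Si](c1ccccc1)(c1ccccc1)C(C)(C)C)CC[C@@H](C)[C@@H](O[Si](CC)(CC)CC)CC[C@H](C)CC#C[C@@H](C)O[Si](C)(C)C(C)(C)C
F19 | step 21 | C13 dimethylsilyl ether | C=C(C)[C@H]1CC[C@@H](C)[C@@H](OC(C)=O)CC[C@H](C)CC#C[C@@H](C)[C@H](O[SiH](C)C)C1
F20 | step 21 | six-membered oxasilacycle | C=C(C)[C@H]1CC[C@@H](C)[C@@H](OC(C)=O)CC[C@H](C)CC2=C[C@@H](C)[C@H](O[Si]2(C)C)C1
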